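The route rests on cutting the O4–C3 bond of the 1,4-dioxane ring. C3 and its exocyclic CH2OH carbon are stored as the two carbons of a terminal oxirane, so that attack of phenoxide O4 of the fused benzene ring B (para to its formyl group) on the inner oxirane carbon closes the six-membered dioxane ring, sets C3 with inversion and releases the hydroxymethyl group in one operation. The precursor is an aryl ether in which benzylic C2 (R) already carries O1 of ring B and the (S)-oxiranyl group, with O4 as a free phenol and the catechol of the C2 aryl ring A masked as a bis-MOM ether.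

Key step: step 9

Remark: locants O1, C2, C3, O4, C4a–C8a refer to the 2,3-dihydro-1,4-benzodioxine core numbered so that C2 bears the aryl group; with this numbering the target is (2R,3R), trans, with OMe on C5 and the propenal chain on C7.

Step 1
Reactants: 1 5-hydroxyvanillin (3,4-dihydroxy-5-methoxybenzaldehyde)
Product: 2 3-methoxy-4,5-bis(methoxymethoxy)benzaldehyde
Conditions: MOMCl (2.6 equiv), iPr2NEt, CH2Cl2, 0 °C to rt
Reagents that add atoms: chloromethyl methyl ether (MOMCl), COCCl
Why: Twofold Williamson-type O-alkylation (MOM protection) should mask both phenols for all the basic steps that follow, the aldehyde being inert to these conditions.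

Step 2
Reactants: 2 3-methoxy-4,5-bis(methoxymethoxy)benzaldehyde; 3 triethyl phosphonoacetate
Product: 4 ethyl (E)-3-[3-methoxy-4,5-bis(methoxymethoxy)phenyl]prop-2-enoate
Conditions: NaH, THF, 0 °C to rt
Reagents that add atoms: none
Why: Horner–Wadsworth–Emmons olefination with the stabilised phosphonate anion should give the E-cinnamate, since the aldehyde is not enolisable and MOM ethers are stable to base.

Step 3
Reactants: 4 ethyl (E)-3-[3-methoxy-4,5-bis(methoxymethoxy)phenyl]prop-2-enoate
Product: 5 (E)-3-[3-methoxy-4,5-bis(methoxymethoxy)phenyl]prop-2-en-1-ol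
Conditions: DIBAL-H (2.3 equiv), CH2Cl2, −78 °C to 0 °C; Rochelle salt work-up
Reagents that add atoms: none
Why: DIBAL-H 1,2-reduction of the α,β-unsaturated ester at low temperature should give the E-allylic alcohol without touching the alkene or the MOM acetals.

Step 4
Reactants: 5 (E)-3-[3-methoxy-4,5-bis(methoxymethoxy)phenyl]prop-2-en-1-ol
Product: 6 [(2S,3S)-3-[3-methoxy-4,5-bis(methoxymethoxy)phenyl]oxiran-2-yl]methanol
Conditions: Ti(OiPr)4 (10 mol %), L-(+)-DIPT (13 mol %), t-BuOOH (decane), 4 Å MS, CH2Cl2, −20 °C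
Reagents that add atoms: tert-butyl hydroperoxide, CC(C)(C)OO
Why: Katsuki–Sharpless asymmetric epoxidation, in which the Ti–L-(+)-tartrate catalyst delivers oxygen to the alkene face that gives the (2S,3S)-epoxy alcohol from E-cinnamyl-type alcohols, so the catalyst sets both stereocentres and the E-alkene sets their trans relationship; the 4-alkoxy group, flanked by two ortho oxygens, is a weak donor, which should keep the benzylic epoxide intact under the catalytic, sieve-dried conditions.

Step 5
Reactants: 1 5-hydroxyvanillin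
Product: 7 3-hydroxy-5-methoxy-4-(prop-2-en-1-yloxy)benzaldehyde (4-O-allyl-5-hydroxyvanillin)
Conditions: allyl bromide (1.05 equiv), NaHCO3, DMF, 40 °C
Reagents that add atoms: allyl bromide, C=CCBr
Why: Regioselective Williamson etherification, in which the 4-OH para to the formyl group is by far the more acidic phenol, so the weak base forms only its phenoxide and one allyl group should go on O4, leaving the 5-OH free.

Step 6
Reactants: 6 [(2S,3S)-3-[3-methoxy-4,5-bis(methoxymethoxy)phenyl]oxiran-2-yl]methanol; 7 3-hydroxy-5-methoxy-4-(prop-2-en-1-yloxy)benzaldehyde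
Product: 8 3-{[(1R,2S)-2,3-dihydroxy-1-[3-methoxy-4,5-bis(methoxymethoxy)phenyl]propyl]oxy}-5-methoxy-4-(prop-2-en-1-yloxy)benzaldehyde
Conditions: 7 (1.5 equiv), aq. NaOH (1.2 equiv, mediator, not consumed), t-BuOH–H2O, 65 °C
Reagents that add atoms: none
Why: Phenoxide opening of a 3-aryl-2,3-epoxy alcohol by SN2 at the benzylic carbon (the known course for aryl glycidols with aryloxides in aqueous base) should bond the 5-oxygen of 7 to C3 with inversion while C2 is untouched, giving the anti diol in a pure addition that splits nothing off; phenol is kept in excess over hydroxide so that no free hydroxide attacks the epoxide.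

Step 7
Reactants: 8 3-{[(1R,2S)-2,3-dihydroxy-1-[3-methoxy-4,5-bis(methoxymethoxy)phenyl]propyl]oxy}-5-methoxy-4-(prop-2-en-1-yloxy)benzaldehyde
Product: 10 3-{(R)-[3-methoxy-4,5-bis(methoxymethoxy)phenyl][(2S)-oxiran-2-yl]methoxy}-5-methoxy-4-(prop-2-en-1-yloxy)benzaldehyde, via primary monotosylate 9 (not isolated)
Conditions: TsCl (1.05 equiv), Et3N, Bu2SnO (2 mol %), CH2Cl2, 0 °C to rt; then K2CO3, MeOH, rt
Reagents that add atoms: none
Why: Stannylene-catalysed sulfonylation picks the primary hydroxyl of the terminal 1,2-diol and the secondary alkoxide then displaces the tosylate (intramolecular Williamson reaction, 3-exo-tet), so no bond to the carbinol stereocentre is broken and it is retained as the (S)-oxirane carbon.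

Step 8
Reactants: 10 3-{(R)-[3-methoxy-4,5-bis(methoxymethoxy)phenyl][(2S)-oxiran-2-yl]methoxy}-5-methoxy-4-(prop-2-en-1-yloxy)benzaldehyde
Product: 11 4-hydroxy-3-{(R)-[3-methoxy-4,5-bis(methoxymethoxy)phenyl][(2S)-oxiran-2-yl]methoxy}-5-methoxybenzaldehyde
Conditions: Pd(PPh3)4 (3 mol %), N-methylaniline (2 equiv), THF, rt
Reagents that add atoms: none
Why: Tsuji–Trost-type deallylation, in which Pd(0) ionises the allyl aryl ether and the weakly basic amine traps the π-allyl unit, should free the phenol under neutral conditions that leave the oxirane, the aldehyde and the MOM ethers alone; a premature ring closure would only anticipate step 9.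

Step 9
Reactants: 11 4-hydroxy-3-{(R)-[3-methoxy-4,5-bis(methoxymethoxy)phenyl][(2S)-oxiran-2-yl]methoxy}-5-methoxybenzaldehyde
Product: 12 (2R,3R)-3-(hydroxymethyl)-5-methoxy-2-[3-methoxy-4,5-bis(methoxymethoxy)phenyl]-2,3-dihydro-1,4-benzodioxine-7-carbaldehyde
Conditions: K2CO3 (0.5 equiv), DMF (0.02 M), 60 °C
Reagents that add atoms: none
Why: Carbonate deprotonates the O4–H phenol (acidified by the para formyl group) and the phenoxide attacks the inner oxirane carbon (future C3) from the side opposite its ring C–O bond, so the O4–C3 bond forms and the oxirane oxygen leaves as the CH2O− alkoxide, which takes a proton from the next phenol molecule and makes the step a base-catalysed isomerisation that splits nothing off. The closest known reaction type is the base-induced cyclisation of catechol mono-glycidyl ethers to 2-hydroxymethyl-1,4-benzodioxanes, an intramolecular phenoxide opening of an epoxide. The dioxane ring (O1, C2, C3, O4, C4a, C8a) closes in the 6-exo-tet mode. The new stereocentre C3 is set by substrate control through stereospecific SN2 inversion of the (S)-oxirane carbon, which gives 3R and, with the untouched 2R centre, the trans ring with aryl and CH2OH both pseudo-equatorial. The step needs 6-exo over 7-endo regioselectivity, which the shorter tether to the inner carbon (six- against seven-membered transition state) should secure, and a pure SN2 path, which the non-acidic medium and the non-benzylic oxirane carbon secure; high dilution suppresses intermolecular opening.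

Step 10
Reactants: 12 (2R,3R)-3-(hydroxymethyl)-5-methoxy-2-[3-methoxy-4,5-bis(methoxymethoxy)phenyl]-2,3-dihydro-1,4-benzodioxine-7-carbaldehyde; 13 (triphenylphosphoranylidene)acetaldehyde
Product: 14 (E)-3-[(2R,3R)-3-(hydroxymethyl)-5-methoxy-2-[3-methoxy-4,5-bis(methoxymethoxy)phenyl]-2,3-dihydro-1,4-benzodioxin-7-yl]prop-2-enal
Conditions: 13 (1.3 equiv), toluene, 85 °C
Reagents that add atoms: none
Why: Wittig reaction of the aryl aldehyde with the stabilised formylmethylene ylide needs no base, tolerates the free primary alcohol and should give the E-enal, as stabilised ylides do.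

Step 11
Reactants: 14 (E)-3-[(2R,3R)-3-(hydroxymethyl)-5-methoxy-2-[3-methoxy-4,5-bis(methoxymethoxy)phenyl]-2,3-dihydro-1,4-benzodioxin-7-yl]prop-2-enal
Product: 15 (E)-3-[(2R,3R)-2-(3,4-dihydroxy-5-methoxyphenyl)-3-(hydroxymethyl)-5-methoxy-2,3-dihydro-1,4-benzodioxin-7-yl]prop-2-enal (CNP0103768.1)
Conditions: 3 M aq. HCl, THF, 45 °C
Reagents that add atoms: none
Why: Acid-catalysed hydrolysis of the two aryl MOM acetals (each releases formaldehyde and methanol) should free the catechol, while the enal, the primary alcohol and the trans-diequatorial benzodioxane should withstand dilute aqueous acid at this temperature.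

Compound list
1 | 5-hydroxyvanillin (3,4-dihydroxy-5-methoxybenzaldehyde) | COc1cc(C=O)cc(O)c1O | starting material
2 | 3-methoxy-4,5-bis(methoxymethoxy)benzaldehyde | COCOc1cc(C=O)cc(OC)c1OCOC | intermediate
3 | triethyl phosphonoacetate | CCOC(=O)CP(=O)(OCC)OCC | starting material
4 | ethyl (E)-3-[3-methoxy-4,5-bis(methoxymethoxy)phenyl]prop-2-enoate | CCOC(=O)/C=C/c1cc(OC)c(OCOC)c(OCOC)c1 | intermediate
5 | (E)-3-[3-methoxy-4,5-bis(methoxymethoxy)phenyl]prop-2-en-1-ol | OC/C=C/c1cc(OC)c(OCOC)c(OCOC)c1 | intermediate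
6 | [(2S,3S)-3-[3-methoxy-4,5-bis(methoxymethoxy)phenyl]oxiran-2-yl]methanol | OC[C@@H]1O[C@H]1c2cc(OC)c(OCOC)c(OCOC)c2 | intermediate
7 | 3-hydroxy-5-methoxy-4-(prop-2-en-1-yloxy)benzaldehyde | COc1cc(C=O)cc(O)c1OCC=C | intermediate
8 | 3-{[(1R,2S)-2,3-dihydroxy-1-[3-methoxy-4,5-bis(methoxymethoxy)phenyl]propyl]oxy}-5-methoxy-4-(prop-2-en-1-yloxy)benzaldehyde | COCOc1c(OC)cc(cc1OCOC)[C@@H](Oc1cc(C=O)cc(OC)c1OCC=C)[C@@H](O)CO | intermediate
9 | (2S,3R)-3-[5-formyl-3-methoxy-2-(prop-2-en-1-yloxy)phenoxy]-2-hydroxy-3-[3-methoxy-4,5-bis(methoxymethoxy)phenyl]propyl 4-methylbenzenesulfonate (primary monotosylate of 8) | COCOc1c(OC)cc(cc1OCOC)[C@@H](Oc1cc(C=O)cc(OC)c1OCC=C)[C@@H](O)COS(=O)(=O)c1ccc(C)cc1 | intermediate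
10 | 3-{(R)-[3-methoxy-4,5-bis(methoxymethoxy)phenyl][(2S)-oxiran-2-yl]methoxy}-5-methoxy-4-(prop-2-en-1-yloxy)benzaldehyde | COCOc1c(OC)cc(cc1OCOC)[C@@H](Oc1cc(C=O)cc(OC)c1OCC=C)[C@@H]1CO1 | intermediate
11 | 4-hydroxy-3-{(R)-[3-methoxy-4,5-bis(methoxymethoxy)phenyl][(2S)-oxiran-2-yl]methoxy}-5-methoxybenzaldehyde | COCOc1c(OC)cc(cc1OCOC)[C@@H](Oc1cc(C=O)cc(OC)c1O)[C@@H]1CO1 | intermediate
12 | (2R,3R)-3-(hydroxymethyl)-5-methoxy-2-[3-methoxy-4,5-bis(methoxymethoxy)phenyl]-2,3-dihydro-1,4-benzodioxine-7-carbaldehyde | COCOc1c(OC)cc(cc1OCOC)[C@H]1Oc2cc(C=O)cc(OC)c2O[C@@H]1CO | intermediate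
13 | (triphenylphosphoranylidene)acetaldehyde | O=CC=P(c1ccccc1)(c1ccccc1)c1ccccc1 | starting material
14 | (E)-3-[(2R,3R)-3-(hydroxymethyl)-5-methoxy-2-[3-methoxy-4,5-bis(methoxymethoxy)phenyl]-2,3-dihydro-1,4-benzodioxin-7-yl]prop-2-enal | COCOc1c(OC)cc(cc1OCOC)[C@H]1Oc2cc(/C=C/C=O)cc(OC)c2O[C@@H]1CO | intermediate
15 | (E)-3-[(2R,3R)-2-(3,4-dihydroxy-5-methoxyphenyl)-3-(hydroxymethyl)-5-methoxy-2,3-dihydro-1,4-benzodioxin-7-yl]prop-2-enal | COc1cc([C@H]2Oc3cc(/C=C/C=O)cc(OC)c3O[C@@H]2CO)cc(O)c1O | target

Total step count: 11. Longest linear sequence: 10 steps (steps 1–4 and 6–11); step 5 is a one-step side branch from 1.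

Steps most likely to fail

1. Step 9 (key step). The formyl-stabilised phenoxide is a weak nucleophile and may react slowly, so attack at the terminal oxirane carbon (7-endo) or intermolecular opening may compete with the 6-exo closure. The fallback closes the same O4–C3 bond by a Mitsunobu etherification in which the seven-membered path is blocked. It sets out from diol 8. The primary hydroxyl is silylated (TBSCl, imidazole, DMF) to the primary tert-butyldimethylsilyl ether F3. The allyl group is then removed as in step 8 to give the free phenol secondary alcohol F4. PPh3 and DIAD in THF should close the dioxane ring by SN2 displacement of the activated secondary hydroxyl by O4 with inversion (S to 3R), giving the silyl-protected benzodioxane F5. TBAF in THF then returns to the route at 12.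

2. Step 6. Under base the epoxy alcohol may shift its oxirane to the chain end (Payne equilibration) and be opened at the terminal carbon, or partial ionisation at the electron-rich benzylic carbon may erode the inversion. The fallback removes the free hydroxyl and so shuts the migration path. It sets out from 6, which is silylated (TBDPSCl, imidazole, DMF) to the tert-butyldiphenylsilyl ether F1. Opening with the caesium phenoxide of 7 (Cs2CO3, DMF, 80 °C) at the benzylic carbon should give the silyl-protected anti aryloxy alcohol F2. TBAF in THF returns to the route at 8.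

3. Step 10. The product enal can itself be olefinated by the ylide and the electron-rich aryl aldehyde may convert slowly, so over-homologation may erode the step. The fallback is a three-stage homologation that cannot over-react. It sets out from 12. Horner–Wadsworth–Emmons olefination with 3 (LiCl, DBU, MeCN) gives the E-acrylate F6. DIBAL-H reduction (CH2Cl2, −78 °C) gives the E-allylic alcohol F7. MnO2 (CH2Cl2, rt) then oxidises only the allylic hydroxyl and returns to the route at 14.

Further compounds
F1 | step 6 | tert-butyl{[(2S,3S)-3-[3-methoxy-4,5-bis(methoxymethoxy)phenyl]oxiran-2-yl]methoxy}diphenylsilane | CC(C)(C)[Si](c1ccccc1)(c1ccccc1)OC[C@@H]1O[C@H]1c1cc(OC)c(OCOC)c(OCOC)c1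
F2 | step 6 | 3-{[(1R,2S)-3-(tert-butyldiphenylsilyloxy)-2-hydroxy-1-[3-methoxy-4,5-bis(methoxymethoxy)phenyl]propyl]oxy}-5-methoxy-4-(prop-2-en-1-yloxy)benzaldehyde | COCOc1c(OC)cc(cc1OCOC)[C@@H](Oc1cc(C=O)cc(OC)c1OCC=C)[C@@H](O)CO[Si](c1ccccc1)(c1ccccc1)C(C)(C)C
F3 | step 9 | 3-{[(1R,2S)-3-(tert-butyldimethylsilyloxy)-2-hydroxy-1-[3-methoxy-4,5-bis(methoxymethoxy)phenyl]propyl]oxy}-5-methoxy-4-(prop-2-en-1-yloxy)benzaldehyde | COCOc1c(OC)cc(cc1OCOC)[C@@H](Oc1cc(C=O)cc(OC)c1OCC=C)[C@@H](O)CO[Si](C)(C)C(C)(C)C
F4 | step 9 | 3-{[(1R,2S)-3-(tert-butyldimethylsilyloxy)-2-hydroxy-1-[3-methoxy-4,5-bis(methoxymethoxy)phenyl]propyl]oxy}-4-hydroxy-5-methoxybenzaldehyde | COCOc1c(OC)cc(cc1OCOC)[C@@H](Oc1cc(C=O)cc(OC)c1O)[C@@H](O)CO[Si](C)(C)C(C)(C)C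
F5 | step 9 | (2R,3R)-3-[(tert-butyldimethylsilyloxy)methyl]-5-methoxy-2-[3-methoxy-4,5-bis(methoxymethoxy)phenyl]-2,3-dihydro-1,4-benzodioxine-7-carbaldehyde | COCOc1c(OC)cc(cc1OCOC)[C@H]1Oc2cc(C=O)cc(OC)c2O[C@@H]1CO[Si](C)(C)C(C)(C)C
F6 | step 10 | ethyl (E)-3-[(2R,3R)-3-(hydroxymethyl)-5-methoxy-2-[3-methoxy-4,5-bis(methoxymethoxy)phenyl]-2,3-dihydro-1,4-benzodioxin-7-yl]prop-2-enoate | COCOc1c(OC)cc(cc1OCOC)[C@H]1Oc2cc(/C=C/C(=O)OCC)cc(OC)c2O[C@@H]1CO
F7 | step 10 | (E)-3-[(2R,3R)-3-(hydroxymethyl)-5-methoxy-2-[3-methoxy-4,5-bis(methoxymethoxy)phenyl]-2,3-dihydro-1,4-benzodioxin-7-yl]prop-2-en-1-ol | COCOc1c(OC)cc(cc1OCOC)[C@H]1Oc2cc(/C=C/CO)cc(OC)c2O[C@@H]1CO
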